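Slowness is what the two earlier runs show, but in one place. In the dawn run target creeps from 3.4% at 0.667 h to 9.7% at 4.00 h, while side product already stands at 64.9% at the first reading, with starting material down to 0.2%. The loss in the dawn run therefore comes early, and we must decide how to charge second reagent for the next run.

| setting | dawn | summer | beta | gamma | epsilon | theta |
|---|---|---|---|---|---|---|
| starting material | 20 mM | 20 mM | 20 mM | 20 mM | 20 mM | 20 mM |
| partner | 80 mM | 80 mM | 80.0 mM | 80.0 mM | 80.0 mM | 80.0 mM |
| second reagent | 30 mM | 15 mM | 30.0 mM | 30.0 mM (fed, over 2.00 h) | 30.0 mM | 30.0 mM |
| remark | run made earlier | run made earlier | everything together in a closed stirred flask, run for 4.0 h | a stirred flask in which second reagent is dosed at a steady rate over 2.00 h without added volume, worked up at 4.0 h | plug flow through a tube for 4.0 h, no back-mixing | one stirred flow tank at steady state, fed with the mixture as stated, mean residence time 4.0 h |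
| time |  |  | 4.0 h | 4.0 h | 4.0 h |  |

dawn run (percent of the starting material charged)

| time / h | target / % | side product / % | starting material / % |
|---|---|---|---|
| 0.667 | 3.4 | 64.9 | 0.2 |
| 1.33 | 6.1 | 65.0 | 0 |
| 2.00 | 7.4 | 65.5 | 0.7 |
| 2.50 | 8.5 | 64.3 | 0 |
| 3.00 | 8.8 | 64.3 | 0.1 |
| 4.00 | 9.7 | 63.4 | 0.3 |

summer run (percent of the starting material charged)

| time / min | target / % | side product / % | starting material / % |
|---|---|---|---|
| 8.00 | 0.8 | 41.5 | 7.2 |
| 15.0 | 1.6 | 43.1 | 0.4 |
| 25.0 | 1.1 | 43.8 | 0 |
| 30.0 | 0.4 | 44.7 | 0 |
| 40.0 | 2.3 | 45.1 | 0.5 |
| 50.0 | 2.1 | 44.8 | 0.3 |

(scatter of a reading: 0.5 percentage points)

- the stated concentrations are those of everything mixed, before any reaction; amounts are the same in each set-up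
- the feed brings no volume worth counting
- the earlier runs were made in a closed, stirred flask

- the set-up with the highest share of target in all that became target or side product, at the outlet or at the end ("none" if the first two lie within 2 percentage points) (beta / gamma / epsilon / theta / none)
- share of target in all that became target or side product, at the outlet or at the end, beta
- share of target in all that became target or side product, at the outlet or at the end, gamma
- share of target in all that became target or side product, at the outlet or at the end, epsilon
- share of target in all that became target or side product, at the outlet or at the end, theta

We take starting material to leave by two routes, one with partner and one with second reagent to side product. The rate by the second route over that by the first is then s·c(second reagent)/c(partner). Integrating over a run, s is ln(c end/c start) of second reagent over the same logarithm for partner, counting what each route consumed. The mean side product of dawn, 64.6%, gives 6.07. The last four readings of summer, with mean 44.6%, give 6.06. So we take s = 6.06, the selectivity factor, the rate constant of the second-reagent route over that of the partner route.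

Charged at once, as in beta, the ratio starts at 2.27. Partner is in excess, so its route is pseudo-first-order. The first summer reading, scaled by the partner's share, gives 10.9 h⁻¹, a lifetime of 0.0917 h. That lifetime is far shorter than the dosing time 2.00 h, and within it gamma's feed supplies about 1.37 mM. Taking that amount as c(second reagent) for as long as starting material lasts in gamma, a rough estimate of ours, the ratio is 0.104, and our estimate of side product is 9.42% of the starting material. We would feed.

The forecast agrees on gamma, with 13.2% for beta, 82% for gamma, 13.2% for epsilon and 14% for theta; of the side product it says “its yield follows the reagent charge”. It puts gamma's side product at about 1 mM, below our 1.88 mM.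

The flask gives gamma, with 13.4% for beta, 76.8% for gamma, 13.4% for epsilon and 13.7% for theta.

    second reagent + intermediate → target (k = 0.180 L mol⁻¹ min⁻¹)
    starting material + partner → intermediate (k = 2.50 L mol⁻¹ min⁻¹)
    starting material + second reagent → side product (k = 15.0 L mol⁻¹ min⁻¹)
    intermediate → decomposed reagent (k = 0.00640 min⁻¹)

In beta the half-life of starting material on the partner path at 0.0185 h is 0.060 h, far shorter than gamma's dosing time 2.00 h, and at 4.00 h gamma holds 1.45 mM of side product, a split of 0.0782 against our 0.104. The neighbour flask, beta with 32 mM of partner, reaches 80.7% side product, and the same logarithms on it give s = 5.99 against our 6.06.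

(The numbers in the tables were generated by integration with constants of no real substance; scatter was added.)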